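The readings stem from a simulated flask from invented constants, and the scatter is random.

A plateau height cannot say why a flask stopped. The alder run flattens near 27.11 mM from 80.0 mM of substrate and 80.0 mM of partner. That fits a step that has reached its balance, and it also fits a partner disappearing by a second way while target forms. The two readings part in the larch run, so there I must choose.

| setting | alder | birch | cedar | maple | larch |
|---|---|---|---|---|---|
| substrate | 80.0 mM | 48.0 mM | 120 mM | 80.0 mM | 40.0 mM |
| partner | 80.0 mM | 48.0 mM | 80.0 mM | 40.0 mM | 240 mM |
| time |  |  |  |  | 53 min |

| run | time / min | [target] / mM |
|---|---|---|
| alder run | 6.6 | 9.34 |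
| alder run | 13 | 15.26 |
| alder run | 20 | 20.08 |
| alder run | 26 | 22.09 |
| alder run | 33 | 23.88 |
| alder run | 40 | 25.58 |
| alder run | 46 | 26.15 |
| alder run | 53 | 27.11 |
| birch run | 6.6 | 3.51 |
| birch run | 13 | 5.96 |
| birch run | 20 | 7.89 |
| birch run | 26 | 8.93 |
| birch run | 33 | 10.28 |
| birch run | 40 | 11.09 |
| birch run | 46 | 11.28 |
| birch run | 53 | 11.47 |
| cedar run | 6.6 | 13.52 |
| cedar run | 13 | 21.56 |
| cedar run | 20 | 27.63 |
| cedar run | 26 | 30.21 |
| cedar run | 33 | 32.78 |
| cedar run | 40 | 34.38 |
| cedar run | 46 | 35.33 |
| cedar run | 53 | 35.76 |
| maple run | 6.6 | 4.73 |
| maple run | 13 | 8.09 |
| maple run | 20 | 10.36 |
| maple run | 26 | 11.49 |
| maple run | 33 | 13.14 |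
| maple run | 40 | 13.60 |
| maple run | 46 | 14.50 |
| maple run | 53 | 14.09 |

(readings scatter by 0.2 mM)

- Overall: substrate + partner -> target.
- Constant volume, constant temperature.
- "The second partner" is partner.
- An order is taken over about fifteen percent of the charge, up and down.

* the power of [partner] that the first rate follows, about the charge of the alder run; measure it at two percent of substrate made into target
* the power of [substrate] that the first rate follows, about the charge of the alder run; measure it at two percent of substrate made into target (one fixed amount of target, the same in the runs compared)
* target in the larch run at 53 min, as a share of the substrate charged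

I reckon the second reading as my own. Put into the integrated second-order law, the first alder reading gives a forward constant k of 0.250 /M/min, a reading with its scatter. In the cedar run substrate stands above partner, so I give each partner two exits: into target at k times the mean substrate S, and away at λ. With the back step left out, target over partner lost then equals kS/λ. But partner not in target also holds free partner: the cedar run still rises from 34.38 mM to 35.76 mM between 40 min and 53 min, a slope of 0.106 mM/min. Dividing that slope by k times the substrate left at 46 min reads free partner as 5.01 mM, so 39.7 mM counts as lost there. With S at 102 mM, this gives 0.0288 /min for λ, my reading of the partner loss constant, the share of free partner disappearing per minute.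

Now the ladder for the larch run. The first rung is the substrate clock, one over k times the partner charge: 16.6 min. Substrate is the limiting reagent there, 40.0 mM against 240 mM of partner, and I ignore both what target draws from partner and the back step. The second rung is the partner clock, one over λ: 34.8 min, longer than the substrate clock but shorter than the 53 min asked. So partner fades while substrate is still turning. By 53 min substrate has lived through 1.63 substrate clocks, the partner charge times k times one minus e to the minus λt, over λ, and not the 3.19 that a steady partner gives. My reckoning is one minus e to the minus that count: 80.5 % of the substrate as target.

The forecast gives orders of 1 in partner and 1 in substrate and 67 % for the larch run, on these grounds: “The target levels off far below the charge in every run, so the reaction looks reversible.” My figure stands above its figure.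

The flask gives orders of 1.0 in partner and 1.0 in substrate, and 75.9 % in the larch run at 53 min, which is 8.9 percentage points above the forecast and below my figure.

    substrate + partner ⇌ target (0.2760 /M/min, 0.003084 /min)
    partner → lost reagent (0.02538 /min)

Fitted to the readings, the main steps alone leave a root mean square residual of 1.3 in units of the scatter, the true steps 0.99. In the maple run, with mean substrate at 73.0 mM, λ of 0.0288 /min joins k times that substrate for a total partner exit of 0.0470 /min. The share of the 40.0 mM of partner taking the target exit, over that time, gives 14.3 mM of target at 53 min, where the maple reading is 14.09 mM.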